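## The problem

Atom labels O1 and C2–C5 refer to the oxolane ring of the target 17 throughout.

Target 17 is a 2,5-diaryl-3,4-dimethyloxolane: one five-membered ring with four contiguous stereocentres, ring A (3-hydroxy-4,5-dimethoxyphenyl) on C2 and ring B (3,4,5-trimethoxyphenyl) on C5. The configuration (2S,3S,4R,5R) means 2,3-trans, 3,4-cis and 4,5-trans: the aryl groups are cis to each other, the methyl groups are cis to each other, and each aryl group is trans to the methyl group beside it. Rings A and B differ by one O-methyl group only, so with equal rings the molecule would be meso; the absolute configuration is therefore the decision which benzylic carbon carries which ring, and the rings must enter as separate building blocks on a scaffold of defined handedness. C2 and C5 are benzylic ether carbons beside electron-rich arenes and can be reset through the benzylic cation, the isomer with both aryl groups trans to their methyl neighbours being the most stable of the 3,4-cis series; C3 and C4 cannot be corrected once made, so they must be set firmly and can then dictate C2 and C5, while before ring closure a benzylic centre held in a ring can control C4 and C3. The cis-dimethyl pair is the contra-thermodynamic element, so C3 and C4 must not pass through a planar stage after they are set. The fragile groups are the two benzylic C–O bonds (acid: Friedel–Crafts closure to an aryltetralin or E1 loss; hydrogenolysis) and the phenol of ring A, which needs a mask that comes off without harming them. The enabling feature is that O1–C5–C4–C3 plus the methyl carbon on C3 have the connectivity of a γ-aryl butenolide (O1 = ring oxygen, C5 = γ-carbon with ring B, C4 = β-carbon, C3 = α-carbon, methyl carbon = carbonyl carbon), so that C4–CH3 and C2–C3 can be made by conjugate addition and enolate aldol reaction on one small chiral lactone. Because the carbonyl carbon ends as a methyl group and the aldol carbon as a ring carbon, the trans,trans-lactone that enolate chemistry gives by default is the direct precursor of the cis-dimethyl oxolane.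

## Retrosynthesis

**17 ⇒ 16 ⇒ 15.** Two C–O bonds are cut first: the phenol of 17 goes back to the benzyl ether 16, and the C3 methyl group of 16 to the mesyloxymethyl group of 15 (hydride in the forward sense). The neighbouring option, removing this oxygen before the ring is closed, would expose a 4-hydroxy sulfonate to a basic hydride; the C5 alkoxide would then close onto the primary carbon and give the wrong oxolane. With the ring closed the C5 oxygen is an ether and cannot interfere. Compound 15 is no simpler in skeleton, but its future methyl carbon carries an oxygen, which traces back to a lactone carbonyl. The forward steps need an SN2 hydride displacement at a β-branched primary sulfonate and a hydrogenolysis that takes the O-benzyl group but spares the two ring benzylic ethers.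

**15 ⇒ 14.** The O1–C2 bond is cut, opening the oxolane to the diol mesylate 14. O1–C2 is preferred over O1–C5 as the formal cut because C2 is the one centre the earlier chemistry leaves uncontrolled, so it should be formed in a step that selects the trans arrangement by itself. Chemically either benzylic carbinol of 14 may ionise, and both channels lead to the same 2,3-trans-4,5-trans ring because that isomer is the kinetic and the thermodynamic product for a fixed cis C3/C4 pair. Compound 14 is acyclic and carries defined centres only at C3, C4 and C5. The forward step must ionise a trialkoxybenzylic carbinol under mild Lewis acid and have the other hydroxyl capture the cation faster than the second arene or proton loss can.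

**14 ⇒ 13 ⇒ 12.** The mesylate is removed (S–O cut) to give triol 13, and the two C–O single bonds at the primary carbon and at C5 are rejoined as the ester of lactone 12. Sulfonylating the primary hydroxyl, and not protecting it, is chosen because the same group later serves as the leaving group, which saves a protection and a deprotection. Lactone 12 is simpler in that one ring holds O1 and the latent methyl carbon in a single functional group and leaves the C2 hydroxyl as the only free one. Forward, a lactone reduction and a primary-selective sulfonylation are needed.

**12 ⇒ 6 + 8 + 9.** The C4–CH3 bond and the C2–C3 bond are cut together, giving butenolide 6, aldehyde 8 and the methyl donor lithium dimethylcuprate 9. The neighbouring cuts are less economical: methylating C3 of a preformed lactone would give the trans-dimethyl series, and cutting C3–C4 would require two stereodefined partners. Here three contiguous centres (C3, C4, C5) collapse to the single centre of 6, and ring A arrives as an achiral aldehyde. The forward reaction must add methyl to the β-carbon anti to the C5 aryl group and trap the enolate at C3 anti to the new methyl group before it equilibrates.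

**6 ⇒ 4 ⇒ 1 + 2, and 8 ⇒ 7.** The butenolide ring is opened at the lactone C–O bond and the Z-alkene is taken back to an alkyne, giving γ-hydroxy ynoate 4; the bond between the carbinol carbon and the alkyne is then cut to give 3,4,5-trimethoxybenzaldehyde 1 and methyl propiolate 2. This cut is preferred over building the lactone from a keto acid because one catalytic asymmetric C–C bond formation delivers all four butenolide carbons at the right oxidation level. Aldehyde 8 comes from 3-hydroxy-4,5-dimethoxybenzaldehyde 7 by O-benzylation. The forward chemistry needs an enantioselective alkynylation and a cis-selective semi-hydrogenation that does not racemise the γ-aryl butenolide.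

## Roads not taken

**Alternative 1:** a donor–acceptor cyclopropane and an aldehyde are joined in a (3+2) annulation, cutting O1–C2 and C4–C5. Sn(OTf)2 (divalent tin) would activate the cis-configured cyclopropane diester A2 (ring A as donor); the oxygen of aldehyde 1 attacks the donor carbon with inversion and the malonate carbon closes onto the carbonyl carbon, giving the 2,5-cis oxolane diester A1.
- Merits: the ring and two bonds form in one convergent, catalytic step, and the 2,5-cis outcome inherent to this annulation is the diaryl relationship of 17. In convergence and in closing the ring at the key step this road is better than the chosen one.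
- Weak points: C4 emerges as a gem-diester. One ester must be removed and the other reduced to methyl (decarboxylation, reduction, sulfonylation, hydride), and the decarboxylation creates an epimerisable centre flanked by a methyl group on one face and an aryl group on the other, so neither configuration is clearly preferred. A2 must be made as a single enantiomer with cis aryl and methyl groups, and cyclopropanes with electron-rich aryl donors tend to ring-open reversibly under the Lewis acid, which erodes the stereospecific inversion that the absolute configuration depends on.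
- Against this the chosen plan sets C3 and C4 by relay from one catalytically made centre, and its only epimerisable carbon (C3 of the lactone) has kinetic and thermodynamic preferences that coincide.

**Alternative 2:** a seven-membered vinyl acetal is contracted, cutting C2–C3. TMSOTf would ionise the acetal of dihydrodioxepine A4 to an oxocarbenium ion at C2 and an enol ether, whose carbon attacks C2 to give the oxolane aldehyde A3.
- Merits: the ring is already closed after the key step, and an aldehyde is one reduction level nearer to methyl than a lactone, so the end game from A3 would be about one step shorter than from lactone 12.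
- Weak points: A4 already has to contain the C4/C5 aryl–methyl pair in the correct relative and absolute sense and a regiodefined enol ether, which means an asymmetric crotylation-type step, acetal formation and an olefin isomerisation before the key step. The C2/C3 selectivity of the contraction depends on the ion-pair geometry and is not secured by the substrate. The C3 aldehyde of A3 is epimerisable and, as in Alternative 1, sits between an aryl-bearing and a methyl-bearing carbon of opposite demands, and it has to be cis to the C4 methyl group.
- The chosen plan pays one more step after its key step but builds its stereocentres from a one-stereocentre precursor with default enolate selectivity.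

**Alternative 3:** a bis(1-arylallyl) ether is cyclised by hydrogen-atom transfer, cutting C3–C4. Mn(dpm)3 (trivalent manganese) with PhSiH3 would transfer a hydrogen atom to one vinyl group of ether A6; the secondary radical closes 5-exo onto the other vinyl group and the primary radical is reduced, giving A5, which is identical with 16.
- Merits: ring, C3–C4 bond and both methyl groups form in one step with no redox adjustment afterwards. The chair-like 5-exo transition state predicts the required arrangement (substituents at the radical carbon and the attacked carbon cis, each trans to its aryl-bearing neighbour), and it does not matter which vinyl group receives the hydrogen atom. In step count this is clearly the shortest road, and the chosen plan cannot match it there.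
- Weak points: C3 and C4 are the two centres that cannot be corrected afterwards, and here both would be set by a radical cyclisation whose selectivity is a preference and not a constraint. The radical at C3 lies next to a doubly activated C2–H bond (benzylic and α-oxygenated), so hydrogen-atom return to the metal would isomerise the allyl ether to an aryl enol ether and destroy C2. The unsymmetrical ether A6 with two defined benzylic-allylic centres is itself not trivial to make without allylic transposition.
- The chosen plan sets against the brevity a key step of an established reaction class in which C3 and C4 are fixed by ring-constrained anti additions.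

Key step: step 4

Assumption: aldehyde 7 is taken as purchasable, and (R)-BINOL is assigned to step 1 because the alkynyl group is expected to attack the same aldehyde face as alkyl groups do in this catalyst system; the sense would be checked on the first batch and the ligand antipode used if it proves opposite.

## Route

Step 1
Reactants: 1 3,4,5-trimethoxybenzaldehyde; 2 methyl propiolate
Product: 4 methyl (4S)-4-hydroxy-4-(3,4,5-trimethoxyphenyl)but-2-ynoate, via ethyl(3-methoxy-3-oxoprop-1-ynyl)zinc 3 (not isolated)
Conditions: 2, ZnEt2, (R)-BINOL (40 mol %), HMPA, CH2Cl2, rt; Ti(OiPr)4; then 1, rt; aq. NH4Cl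
Reagents that add atoms: none
Why: Catalytic enantioselective alkynylation of an aldehyde: ZnEt2 metalates 2 to the alkynylzinc 3, which adds to the aldehyde bound to the titanium BINOLate, the ligand fixing the face so that the (S)-carbinol (future C5) should result; aromatic aldehydes are the standard substrates of this reaction type.

Step 2
Reactants: 4 methyl (4S)-4-hydroxy-4-(3,4,5-trimethoxyphenyl)but-2-ynoate
Product: 6 (5R)-5-(3,4,5-trimethoxyphenyl)furan-2(5H)-one, via methyl (2Z,4R)-4-hydroxy-4-(3,4,5-trimethoxyphenyl)but-2-enoate 5 (not isolated)
Conditions: H2 (1 atm), Pd/CaCO3 poisoned with Pb(OAc)2, quinoline, EtOAc, rt; then PPTS (cat.), CH2Cl2, rt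
Reagents that add atoms: none
Why: cis-Semi-hydrogenation of the alkyne puts hydroxyl and ester on the same side of the Z-alkene, so 5 should lactonise with loss of methanol under mild acid; no bond at the stereocentre is touched, and the descriptor changes from S to R only because the unsaturated substituent drops in priority below the aryl group.

Step 3
Reactants: 7 3-hydroxy-4,5-dimethoxybenzaldehyde
Product: 8 3-benzyloxy-4,5-dimethoxybenzaldehyde
Conditions: BnBr, K2CO3, DMF, rt
Reagents that add atoms: benzyl bromide, BrCc1ccccc1
Why: Williamson ether synthesis on the phenoxide; the benzyl ether tolerates cuprate, hydride, sulfonylation and Lewis acid and is removed at the end by hydrogenolysis.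

Step 4
Reactants: 6 (5R)-5-(3,4,5-trimethoxyphenyl)furan-2(5H)-one; 8 3-benzyloxy-4,5-dimethoxybenzaldehyde
Product: 12 (3S,4R,5R)-3-[(3-benzyloxy-4,5-dimethoxyphenyl)(hydroxy)methyl]-4-methyl-5-(3,4,5-trimethoxyphenyl)oxolan-2-one as both carbinol epimers, via lithium dimethylcuprate 9 (not isolated), via lithium lactone enolate 10 (not isolated), via chlorozinc lactone enolate 11 (not isolated)
Conditions: MeLi, CuBr·SMe2, Et2O, −20 °C; 6, THF, −78 °C; ZnCl2 (in Et2O), −78 °C; 8, −78 → −40 °C; aq. NH4Cl
Reagents that add atoms: methyllithium, [Li]C
Why: Cuprate 9 (monovalent copper) should bind the enone of 6 on the face away from the C5 aryl group, add oxidatively at the β-carbon to a trivalent copper intermediate and eliminate reductively, forming the C4–CH3 bond and the lithium enolate 10. ZnCl2 converts 10 into the less basic chlorozinc enolate 11, which adds to aldehyde 8 through a closed six-membered transition state and forms the C2–C3 bond as a zinc aldolate that resists retro-aldol cleavage and dehydration. The closest known reaction type is the one-pot conjugate addition and enolate trapping of organocuprates, γ-substituted butenolides and aldehydes or alkyl halides. No ring is closed in this step; the lactone ring of 6 is carried through unchanged. C4 is controlled by C5 (methyl enters anti to the aryl group) and C3 by C4 (the aldehyde approaches the enolate face anti to the new β-methyl group), giving the 3,4-trans-4,5-trans lactone, while the carbinol carbon forms without control and is reset in step 7. The step needs 1,4- over 1,2-addition, secured by the soft cuprate; trapping of a regiodefined enolate before proton transfer, secured by generating it at −78 °C and transmetalating to zinc; and no γ-deprotonation of 6, which would racemise C5, secured by the low basicity of the cuprate.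

Step 5
Reactants: 12 (3S,4R,5R)-3-[(3-benzyloxy-4,5-dimethoxyphenyl)(hydroxy)methyl]-4-methyl-5-(3,4,5-trimethoxyphenyl)oxolan-2-one
Product: 13 (2R,3R,4R)-1-(3-benzyloxy-4,5-dimethoxyphenyl)-2-(hydroxymethyl)-3-methyl-4-(3,4,5-trimethoxyphenyl)butane-1,4-diol as both C1 epimers
Conditions: LiAlH4, THF, 0 °C; then H2O, aq. NaOH
Reagents that add atoms: none
Why: Hydride reduction of the lactone to the 1,4-diol turns the carbonyl carbon into the primary carbinol and frees the C5 hydroxyl; at 0 °C reduction should outrun retro-aldol cleavage of the aluminium aldolate, and no stereocentre is touched.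

Step 6
Reactants: 13 (2R,3R,4R)-1-(3-benzyloxy-4,5-dimethoxyphenyl)-2-(hydroxymethyl)-3-methyl-4-(3,4,5-trimethoxyphenyl)butane-1,4-diol
Product: 14 (2R,3R,4R)-2-[(3-benzyloxy-4,5-dimethoxyphenyl)(hydroxy)methyl]-4-hydroxy-3-methyl-4-(3,4,5-trimethoxyphenyl)butyl methanesulfonate as both carbinol epimers
Conditions: MsCl (1.05 equiv), 2,4,6-collidine, CH2Cl2, −20 → 0 °C; cold aq. work-up, used at once
Reagents that add atoms: methanesulfonyl chloride, CS(=O)(=O)Cl
Why: Primary-selective sulfonylation with a hindered weak base; the two benzylic secondary hydroxyls are far slower, and without alkoxide formation the 5-exo displacement of the β-branched primary mesylate by the C5 hydroxyl should be slow at or below 0 °C, so 14 is not stored.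

Step 7
Reactants: 14 (2R,3R,4R)-2-[(3-benzyloxy-4,5-dimethoxyphenyl)(hydroxy)methyl]-4-hydroxy-3-methyl-4-(3,4,5-trimethoxyphenyl)butyl methanesulfonate
Product: 15 [(2S,3R,4R,5R)-2-(3-benzyloxy-4,5-dimethoxyphenyl)-4-methyl-5-(3,4,5-trimethoxyphenyl)oxolan-3-yl]methyl methanesulfonate
Conditions: BF3·OEt2 (30 mol %), CH2Cl2, −40 → 0 °C; aq. NaHCO3
Reagents that add atoms: none
Why: Dehydrative SN1 cycloetherification (5-exo capture of a trialkoxybenzylic cation by the other benzylic hydroxyl); the new C–O bond forms trans to the neighbouring ring substituent, so both C2 epimers of 14 should converge on the 2,3-trans ring. If C5 ionises instead it recloses trans to the C4 methyl group, and any 2,3-cis isomer re-ionises readily because of its all-cis strain; the sulfonate keeps the primary oxygen from competing as a nucleophile.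

Step 8
Reactants: 15 [(2S,3R,4R,5R)-2-(3-benzyloxy-4,5-dimethoxyphenyl)-4-methyl-5-(3,4,5-trimethoxyphenyl)oxolan-3-yl]methyl methanesulfonate
Product: 16 (2S,3S,4R,5R)-2-(3-benzyloxy-4,5-dimethoxyphenyl)-3,4-dimethyl-5-(3,4,5-trimethoxyphenyl)oxolane
Conditions: LiBHEt3, THF, 0 °C → rt
Reagents that add atoms: none
Why: SN2 displacement of the primary mesylate by a nucleophilic borohydride turns the former carbonyl carbon into the C3 methyl group; no alkoxide is present, the ring ethers and the benzyl ether are inert, and the C3 descriptor changes from R to S by priority only.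

Step 9
Reactants: 16 (2S,3S,4R,5R)-2-(3-benzyloxy-4,5-dimethoxyphenyl)-3,4-dimethyl-5-(3,4,5-trimethoxyphenyl)oxolane
Product: 17 5-[(2S,3S,4R,5R)-3,4-dimethyl-5-(3,4,5-trimethoxyphenyl)oxolan-2-yl]-2,3-dimethoxyphenol
Conditions: H2 (1 atm), Pd/C, EtOAc, rt
Reagents that add atoms: none
Why: Hydrogenolysis of the aryl benzyl ether over zerovalent palladium; under neutral conditions at 1 atm the unhindered O-benzyl group should cleave well before the hindered, doubly substituted ring benzylic C–O bonds.

## Compound list

1 | 3,4,5-trimethoxybenzaldehyde | COc1cc(C=O)cc(OC)c1OC | starting material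
2 | methyl propiolate | C#CC(=O)OC | starting material
3 | ethyl(3-methoxy-3-oxoprop-1-ynyl)zinc | CC[Zn]C#CC(=O)OC | intermediate (not isolated)
4 | methyl (4S)-4-hydroxy-4-(3,4,5-trimethoxyphenyl)but-2-ynoate | COC(=O)C#C[C@@H](O)c1cc(OC)c(OC)c(OC)c1 | intermediate
5 | methyl (2Z,4R)-4-hydroxy-4-(3,4,5-trimethoxyphenyl)but-2-enoate | COC(=O)/C=C\[C@@H](O)c1cc(OC)c(OC)c(OC)c1 | intermediate (not isolated)
6 | (5R)-5-(3,4,5-trimethoxyphenyl)furan-2(5H)-one | O=C1O[C@@H](c2cc(OC)c(OC)c(OC)c2)C=C1 | intermediate
7 | 3-hydroxy-4,5-dimethoxybenzaldehyde | COc1cc(C=O)cc(O)c1OC | starting material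
8 | 3-benzyloxy-4,5-dimethoxybenzaldehyde | COc1cc(C=O)cc(OCc2ccccc2)c1OC | intermediate
9 | lithium dimethylcuprate | [Li+].C[Cu-]C | intermediate (not isolated)
10 | lithium (4R,5R)-4-methyl-5-(3,4,5-trimethoxyphenyl)-4,5-dihydrofuran-2-olate | [Li]OC1=C[C@@H](C)[C@H](c2cc(OC)c(OC)c(OC)c2)O1 | intermediate (not isolated)
11 | chlorozinc (4R,5R)-4-methyl-5-(3,4,5-trimethoxyphenyl)-4,5-dihydrofuran-2-olate | Cl[Zn]OC1=C[C@@H](C)[C@H](c2cc(OC)c(OC)c(OC)c2)O1 | intermediate (not isolated)
12 | (3S,4R,5R)-3-[(3-benzyloxy-4,5-dimethoxyphenyl)(hydroxy)methyl]-4-methyl-5-(3,4,5-trimethoxyphenyl)oxolan-2-one (both carbinol epimers) | COc1cc(C(O)[C@H]2C(=O)O[C@@H](c3cc(OC)c(OC)c(OC)c3)[C@@H]2C)cc(OCc4ccccc4)c1OC | intermediate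
13 | (2R,3R,4R)-1-(3-benzyloxy-4,5-dimethoxyphenyl)-2-(hydroxymethyl)-3-methyl-4-(3,4,5-trimethoxyphenyl)butane-1,4-diol (both C1 epimers) | COc1cc(C(O)[C@@H](CO)[C@@H](C)[C@@H](O)c2cc(OC)c(OC)c(OC)c2)cc(OCc3ccccc3)c1OC | intermediate
14 | (2R,3R,4R)-2-[(3-benzyloxy-4,5-dimethoxyphenyl)(hydroxy)methyl]-4-hydroxy-3-methyl-4-(3,4,5-trimethoxyphenyl)butyl methanesulfonate (both carbinol epimers) | COc1cc(C(O)[C@@H](COS(C)(=O)=O)[C@@H](C)[C@@H](O)c2cc(OC)c(OC)c(OC)c2)cc(OCc3ccccc3)c1OC | intermediate
15 | [(2S,3R,4R,5R)-2-(3-benzyloxy-4,5-dimethoxyphenyl)-4-methyl-5-(3,4,5-trimethoxyphenyl)oxolan-3-yl]methyl methanesulfonate | COc1cc([C@H]2O[C@@H](c3cc(OC)c(OC)c(OC)c3)[C@H](C)[C@@H]2COS(C)(=O)=O)cc(OCc4ccccc4)c1OC | intermediate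
16 | (2S,3S,4R,5R)-2-(3-benzyloxy-4,5-dimethoxyphenyl)-3,4-dimethyl-5-(3,4,5-trimethoxyphenyl)oxolane | COc1cc([C@H]2O[C@@H](c3cc(OC)c(OC)c(OC)c3)[C@H](C)[C@@H]2C)cc(OCc4ccccc4)c1OC | intermediate
17 | 5-[(2S,3S,4R,5R)-3,4-dimethyl-5-(3,4,5-trimethoxyphenyl)oxolan-2-yl]-2,3-dimethoxyphenol | COc1cc([C@H]2O[C@@H](c3cc(OC)c(OC)c(OC)c3)[C@H](C)[C@@H]2C)cc(O)c1OC | target

## Step count and risks

Total step count: 9. Longest linear sequence: 8 steps (steps 1, 2, 4, 5, 6, 7, 8 and 9 from aldehyde 1); step 3 is the one-step side branch.

**Step 4 (key step).** The most likely failure is incomplete or unselective enolate trapping. In the presence of copper and lithium salts the enolate may add slowly to the electron-rich aldehyde, so that proton transfer, reversal of the aldol addition or γ-deprotonation of unreacted 6 lowers conversion and the 3,4-trans selectivity. The fallback separates the two bond formations. Setting out from 6, conjugate addition of Me2CuLi alone with a protic quench should give (4R,5R)-4-methyl-5-(3,4,5-trimethoxyphenyl)oxolan-2-one F1, which is purified. Its enolate is then made with LiHMDS in THF at −78 °C in the absence of copper and added to 8, the electrophile again entering anti to the C4 methyl group, and the route is rejoined at 12.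

**Step 7.** The most likely failure is diversion of the benzylic cation under acid. Ionisation is reversible, so a long-lived open cation can alkylate the other arene (aryltetralin formation) or lose a proton (which would scramble C3 or C4), and reclosure after C5 ionisation may leave some 2,3-cis ring if convergence is incomplete. The fallback changes the activation mode. Setting out from 14, MsCl and Et3N in CH2Cl2 at 0 °C sulfonylate a benzylic hydroxyl, which ionises irreversibly in basic medium and closes kinetically. This should give 15 together with its C2 epimer, [(2R,3R,4R,5R)-2-(3-benzyloxy-4,5-dimethoxyphenyl)-4-methyl-5-(3,4,5-trimethoxyphenyl)oxolan-3-yl]methyl methanesulfonate F2. The mixture is reduced with LiBHEt3 to 16 and (2R,3S,4R,5R)-2-(3-benzyloxy-4,5-dimethoxyphenyl)-3,4-dimethyl-5-(3,4,5-trimethoxyphenyl)oxolane F3. F3 is then epimerised to 16 by brief exposure to catalytic BF3·OEt2 at low temperature, driven by relief of the all-cis strain, and the route is rejoined at 16.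

**Step 6.** The most likely failure is premature intramolecular displacement of the primary mesylate by the C5 hydroxyl (5-exo), which would give the isomeric 2-aryl oxolane, or partial sulfonylation of a benzylic hydroxyl. The fallback blocks the primary oxygen with a group that is not a leaving group. Setting out from 13, TBDPSCl and imidazole should give (2R,3R,4R)-1-(3-benzyloxy-4,5-dimethoxyphenyl)-2-[(tert-butyldiphenylsilyloxy)methyl]-3-methyl-4-(3,4,5-trimethoxyphenyl)butane-1,4-diol F4. Cycloetherification with catalytic BF3·OEt2 then gives tert-butyl{[(2S,3R,4R,5R)-2-(3-benzyloxy-4,5-dimethoxyphenyl)-4-methyl-5-(3,4,5-trimethoxyphenyl)oxolan-3-yl]methoxy}diphenylsilane F5. TBAF releases [(2S,3R,4R,5R)-2-(3-benzyloxy-4,5-dimethoxyphenyl)-4-methyl-5-(3,4,5-trimethoxyphenyl)oxolan-3-yl]methanol F6, and MsCl with Et3N converts it into 15, where the route is rejoined.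

**Step 2.** The most likely failure is over-reduction, since the Z-enoate and the butenolide are themselves reducible, or racemisation of the γ-aryl butenolide through deprotonation at its benzylic γ-carbon by the amine additive. The fallback accepts full reduction and reinstalls the double bond. Setting out from 4, exhaustive hydrogenation of the triple bond over PtO2 followed by acid lactonisation should give (5R)-5-(3,4,5-trimethoxyphenyl)oxolan-2-one F7. LDA and PhSeBr give (5R)-3-(phenylselanyl)-5-(3,4,5-trimethoxyphenyl)oxolan-2-one F8, and oxidation with H2O2 triggers selenoxide syn-elimination to 6, where the route is rejoined.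

**Step 1.** The most likely failure is insufficient enantioselectivity, or the opposite facial sense, in the alkynylation of this electron-rich aldehyde, together with base-induced isomerisation of the γ-hydroxy ynoate. The fallback sets the carbinol by ketone reduction. Setting out from 1, a Stetter reaction with methyl acrylate (thiazolium carbene catalyst, Et3N) should give methyl 4-oxo-4-(3,4,5-trimethoxyphenyl)butanoate F9. Asymmetric transfer hydrogenation with RuCl(p-cymene)[(R,R)-TsDPEN] and HCO2H/Et3N, the (R,R)-catalyst being expected to give the (R)-carbinol, followed by lactonisation gives the lactone F7 of the preceding fallback. This is carried through F8 to 6, where the route is rejoined.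

## Further compounds

F1 | step 4 | (4R,5R)-4-methyl-5-(3,4,5-trimethoxyphenyl)oxolan-2-one | C[C@@H]1CC(=O)O[C@H]1c2cc(OC)c(OC)c(OC)c2
F2 | step 7 | [(2R,3R,4R,5R)-2-(3-benzyloxy-4,5-dimethoxyphenyl)-4-methyl-5-(3,4,5-trimethoxyphenyl)oxolan-3-yl]methyl methanesulfonate | COc1cc([C@@H]2O[C@@H](c3cc(OC)c(OC)c(OC)c3)[C@H](C)[C@@H]2COS(C)(=O)=O)cc(OCc4ccccc4)c1OC
F3 | step 7 | (2R,3S,4R,5R)-2-(3-benzyloxy-4,5-dimethoxyphenyl)-3,4-dimethyl-5-(3,4,5-trimethoxyphenyl)oxolane | COc1cc([C@@H]2O[C@@H](c3cc(OC)c(OC)c(OC)c3)[C@H](C)[C@@H]2C)cc(OCc4ccccc4)c1OC
F4 | step 6 | (2R,3R,4R)-1-(3-benzyloxy-4,5-dimethoxyphenyl)-2-[(tert-butyldiphenylsilyloxy)methyl]-3-methyl-4-(3,4,5-trimethoxyphenyl)butane-1,4-diol (both C1 epimers) | COc1cc(C(O)[C@@H](CO[Si](c2ccccc2)(c3ccccc3)C(C)(C)C)[C@@H](C)[C@@H](O)c4cc(OC)c(OC)c(OC)c4)cc(OCc5ccccc5)c1OC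
F5 | step 6 | tert-butyl{[(2S,3R,4R,5R)-2-(3-benzyloxy-4,5-dimethoxyphenyl)-4-methyl-5-(3,4,5-trimethoxyphenyl)oxolan-3-yl]methoxy}diphenylsilane | COc1cc([C@H]2O[C@@H](c3cc(OC)c(OC)c(OC)c3)[C@H](C)[C@@H]2CO[Si](c4ccccc4)(c5ccccc5)C(C)(C)C)cc(OCc6ccccc6)c1OC
F6 | step 6 | [(2S,3R,4R,5R)-2-(3-benzyloxy-4,5-dimethoxyphenyl)-4-methyl-5-(3,4,5-trimethoxyphenyl)oxolan-3-yl]methanol | COc1cc([C@H]2O[C@@H](c3cc(OC)c(OC)c(OC)c3)[C@H](C)[C@@H]2CO)cc(OCc4ccccc4)c1OC
F7 | step 2 | (5R)-5-(3,4,5-trimethoxyphenyl)oxolan-2-one | O=C1O[C@@H](c2cc(OC)c(OC)c(OC)c2)CC1
F8 | step 2 | (5R)-3-(phenylselanyl)-5-(3,4,5-trimethoxyphenyl)oxolan-2-one (both C3 epimers) | O=C1O[C@@H](c2cc(OC)c(OC)c(OC)c2)CC1[Se]c3ccccc3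
F9 | step 1 | methyl 4-oxo-4-(3,4,5-trimethoxyphenyl)butanoate | COC(=O)CCC(=O)c1cc(OC)c(OC)c(OC)c1
A1 | alternative 1 | dimethyl (2S,4S,5S)-5-(3-benzyloxy-4,5-dimethoxyphenyl)-4-methyl-2-(3,4,5-trimethoxyphenyl)oxolane-3,3-dicarboxylate | COc1cc([C@H]2O[C@@H](c3cc(OC)c(OC)c(OC)c3)C(C(=O)OC)(C(=O)OC)[C@@H]2C)cc(OCc4ccccc4)c1OC
A2 | alternative 1 | dimethyl (2R,3R)-2-(3-benzyloxy-4,5-dimethoxyphenyl)-3-methylcyclopropane-1,1-dicarboxylate (aryl and methyl cis) | COC(=O)C1(C(=O)OC)[C@@H](c2cc(OC)c(OC)c(OCc3ccccc3)c2)[C@H]1C
A3 | alternative 2 | (2S,3S,4R,5R)-2-(3-benzyloxy-4,5-dimethoxyphenyl)-4-methyl-5-(3,4,5-trimethoxyphenyl)oxolane-3-carbaldehyde | COc1cc([C@H]2O[C@@H](c3cc(OC)c(OC)c(OC)c3)[C@H](C)[C@@H]2C=O)cc(OCc4ccccc4)c1OC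
A4 | alternative 2 | (4R,5R)-2-(3-benzyloxy-4,5-dimethoxyphenyl)-5-methyl-4-(3,4,5-trimethoxyphenyl)-4,5-dihydro-1,3-dioxepine (acetal carbon as either epimer) | COc1cc(C2OC=C[C@@H](C)[C@H](c3cc(OC)c(OC)c(OC)c3)O2)cc(OCc4ccccc4)c1OC
A5 | alternative 3 | (2S,3S,4R,5R)-2-(3-benzyloxy-4,5-dimethoxyphenyl)-3,4-dimethyl-5-(3,4,5-trimethoxyphenyl)oxolane | COc1cc([C@H]2O[C@@H](c3cc(OC)c(OC)c(OC)c3)[C@H](C)[C@@H]2C)cc(OCc4ccccc4)c1OC
A6 | alternative 3 | 1-benzyloxy-2,3-dimethoxy-5-[(1S)-1-{[(1R)-1-(3,4,5-trimethoxyphenyl)prop-2-en-1-yl]oxy}prop-2-en-1-yl]benzene | COc1cc([C@H](C=C)O[C@H](C=C)c2cc(OC)c(OC)c(OC)c2)cc(OCc3ccccc3)c1OC
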